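Ring A is assembled last and in one operation: its C4a–C5 and C8–C8a bonds are disconnected so that the oxygenated benzene ring arises from a cyclobutenone and a silyloxyalkyne. The key step exploits the 1,3,5-oxygenation of ring A with C4a lying between O–C5 and O–C8a: a thermal vinylketene benzannulation writes H at C8, OMe at C7, prenyl at C6, a free C5 hydroxyl and a silylated C8a oxygen into the ring, with the two oxygens already differentiated. Its precursor is an (R)-configured triisopropylsilyl ynol ether carrying C2, C3, C4 and the silyl-protected chromene ring B; ring C is then closed by O1–C2 etherification.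

Key step: step 14

Remark on the chemistry: the ring B phenol is carried as a triisopropylsilyl ether, not a tert-butyldimethylsilyl ether, because it must survive aqueous base at rhodium, carbonate in methanol and organolithium reagents before the key step.
Remark on the chemistry: (R)-BINAP is assumed to deliver the aryl group to the same face of furan-2(5H)-one as it does with five- and six-membered cyclic enones, which corresponds to R at the future C3.

Step 1
Reactants: 1 4-bromoresorcinol
Product: 2 2-bromo-5-(triisopropylsilyloxy)phenol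
Conditions: TIPSCl (1.05 equiv), imidazole, CH2Cl2, 0 °C
Reagents that add atoms: triisopropylsilyl chloride, CC(C)[Si](Cl)(C(C)C)C(C)C
Why: Site-selective silylation: the bulky chlorosilane should react at the hydroxyl para to bromine, which has two unsubstituted ortho positions, far faster than at the hydroxyl flanked by bromine, so the oxygen destined to become the chromene oxygen stays free.

Step 2
Reactants: 2 2-bromo-5-(triisopropylsilyloxy)phenol; 3 3-chloro-3-methylbut-1-yne
Product: 4 [4-bromo-3-(2-methylbut-3-yn-2-yloxy)phenoxy]triisopropylsilane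
Conditions: DBU, CuCl2 (0.5 mol %), MeCN, 0 °C
Reagents that add atoms: none
Why: Copper-catalysed O-propargylation of a phenol with a tertiary propargylic chloride (a Williamson-type etherification through a copper acetylide/allenylidene) should give the 1,1-dimethylpropargyl aryl ether under conditions too mild to cleave the aryl silyl ether.

Step 3
Reactants: 4 [4-bromo-3-(2-methylbut-3-yn-2-yloxy)phenoxy]triisopropylsilane
Product: 6 8-bromo-2,2-dimethyl-5-(triisopropylsilyloxy)-2H-chromene, via allenylphenol 5 (not isolated)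
Conditions: PhNEt2, 185 °C
Reagents that add atoms: none
Why: Aromatic propargyl Claisen rearrangement can only be completed at the free ortho carbon between the two oxygens (the other ortho position bears bromine), and allenylphenol 5 should then close to the 2H-chromene by 1,5-hydrogen shift and oxa six-electron electrocyclisation, which fixes the ring B substitution pattern.

Step 4
Reactants: 6 8-bromo-2,2-dimethyl-5-(triisopropylsilyloxy)-2H-chromene
Product: 9 [2,2-dimethyl-5-(triisopropylsilyloxy)-2H-chromen-8-yl]boronic acid, via aryllithium 7 (not isolated), via lithium triisopropoxyborate 8 (not isolated)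
Conditions: n-BuLi, THF, −78 °C; B(Oi-Pr)3, −78 °C → rt; aq NH4Cl
Reagents that add atoms: triisopropyl borate, CC(C)OB(OC(C)C)OC(C)C; water, O
Why: Bromine–lithium exchange at −78 °C, borylation of aryllithium 7 and hydrolysis of borate 8 is the standard arylboronic acid synthesis, and neither the silyl ether nor the chromene alkene reacts with n-BuLi at this temperature.

Step 5
Reactants: 9 [2,2-dimethyl-5-(triisopropylsilyloxy)-2H-chromen-8-yl]boronic acid; 10 furan-2(5H)-one
Product: 11 (4R)-4-[2,2-dimethyl-5-(triisopropylsilyloxy)-2H-chromen-8-yl]dihydrofuran-2(3H)-one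
Conditions: [RhCl(C2H4)2]2 (1.5 mol %), (R)-BINAP (3.3 mol %), KOH (10 mol %), dioxane/H2O 10:1, 50 °C
Reagents that add atoms: none
Why: Hayashi–Miyaura asymmetric 1,4-addition: the aryl group passes from boron to the BINAP-bound rhodium hydroxide, adds across the butenolide C=C in the enantio-determining insertion and the rhodium enolate is protonated by water, (R)-BINAP steering the aryl group to the face that makes the new stereocentre (the future C3) R.

Step 6
Reactants: 11 (4R)-4-[2,2-dimethyl-5-(triisopropylsilyloxy)-2H-chromen-8-yl]dihydrofuran-2(3H)-one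
Product: 12 (4R)-4-[2,2-dimethyl-5-(triisopropylsilyloxy)-2H-chromen-8-yl]tetrahydrofuran-2-ol (lactol; both anomers)
Conditions: i-Bu2AlH (1.1 equiv), CH2Cl2, −78 °C; aq potassium sodium tartrate
Reagents that add atoms: none
Why: Half-reduction of a gamma-lactone by i-Bu2AlH at −78 °C stops at the aluminium hemiacetal and should give the lactol on work-up, with the stereocentre beta to the carbonyl and therefore untouched.

Step 7
Reactants: 12 (4R)-4-[2,2-dimethyl-5-(triisopropylsilyloxy)-2H-chromen-8-yl]tetrahydrofuran-2-ol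
Product: 13 (2R)-2-[2,2-dimethyl-5-(triisopropylsilyloxy)-2H-chromen-8-yl]pent-4-yn-1-ol
Conditions: dimethyl (1-diazo-2-oxopropyl)phosphonate, K2CO3, MeOH, 0 °C → rt
Reagents that add atoms: dimethyl (1-diazo-2-oxopropyl)phosphonate, COP(=O)(OC)C(=[N+]=[N-])C(C)=O
Why: Ohira–Bestmann (Seyferth–Gilbert) homologation of the hydroxy aldehyde in equilibrium with the lactol should give the terminal alkyne by 1,2-hydrogen shift in the alkylidene carbene, and the non-enolisable beta stereocentre cannot epimerise under carbonate in methanol.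

Step 8
Reactants: 13 (2R)-2-[2,2-dimethyl-5-(triisopropylsilyloxy)-2H-chromen-8-yl]pent-4-yn-1-ol
Product: 14 tert-butyl{(2R)-2-[2,2-dimethyl-5-(triisopropylsilyloxy)-2H-chromen-8-yl]pent-4-ynyloxy}dimethylsilane
Conditions: TBSCl, imidazole, CH2Cl2, rt
Reagents that add atoms: tert-butyldimethylsilyl chloride, CC(C)(C)[Si](C)(C)Cl
Why: Standard silylation of a primary alcohol, required because a free hydroxyl would be acylated by the ketene of the key step.

Step 9
Reactants: 14 tert-butyl{(2R)-2-[2,2-dimethyl-5-(triisopropylsilyloxy)-2H-chromen-8-yl]pent-4-ynyloxy}dimethylsilane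
Product: 17 (4R)-5-(tert-butyldimethylsilyloxy)-4-[2,2-dimethyl-5-(triisopropylsilyloxy)-2H-chromen-8-yl]-1-(triisopropylsilyloxy)pent-1-yne, via lithium acetylide 15 (not isolated), via lithium ynolate 16 (not isolated)
Conditions: n-BuLi, THF, −78 °C; t-BuOOLi (from t-BuOOH and LiN(SiMe3)2), −78 → 0 °C; TIPSOTf, −78 °C
Reagents that add atoms: tert-butyl hydroperoxide, CC(C)(C)OO; triisopropylsilyl trifluoromethanesulfonate, CC(C)[Si](OS(=O)(=O)C(F)(F)F)(C(C)C)C(C)C
Why: Julia oxidation of lithium acetylide 15 with lithium tert-butyl peroxide should transfer oxygen to carbon to give lithium ynolate 16, which the bulky silyl triflate silylates on oxygen to an isolable triisopropylsilyl ynol ether, no bond at the stereocentre being touched.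

Step 10
Reactants: 18 2-methylbut-3-en-2-ol; 19 triethyl orthoacetate
Product: 21 ethyl 5-methylhex-4-enoate, via ketene acetal 20 (not isolated)
Conditions: EtCO2H (cat.), 140 °C, EtOH distilled off
Reagents that add atoms: none
Why: Johnson–Claisen rearrangement: orthoester exchange and loss of ethanol give ketene acetal 20, whose [3,3] sigmatropic shift should deliver the gamma,delta-unsaturated ester and turn the tertiary allylic alcohol into the prenyl-type trisubstituted alkene.

Step 11
Reactants: 21 ethyl 5-methylhex-4-enoate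
Product: 22 5-methylhex-4-enoic acid
Conditions: NaOH, MeOH/H2O, rt; aq HCl
Reagents that add atoms: sodium hydroxide, [Na+].[OH-]
Why: Plain saponification of an unhindered ethyl ester, the isolated trisubstituted alkene being inert to aqueous base.

Step 12
Reactants: 23 chloroacetaldehyde dimethyl acetal
Product: 25 methoxyacetylene, via sodium methoxyacetylide 24 (not isolated)
Conditions: NaNH2 (3.1 equiv), liquid NH3, −33 °C; cold aq NaCl; distil
Reagents that add atoms: none
Why: Sodium amide should effect successive elimination of methanol and hydrogen chloride from the chloroacetal and deprotonate the alkyne to acetylide 24, which is protonated on cold aqueous quench, the classical dehydrohalogenation route to alkoxyacetylenes.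

Step 13
Reactants: 22 5-methylhex-4-enoic acid; 25 methoxyacetylene
Product: 28 3-methoxy-4-(3-methylbut-2-enyl)cyclobut-2-enone (racemic), via acid chloride 26 (not isolated), via prenylketene 27 (not isolated)
Conditions: (COCl)2, DMF (cat.), CH2Cl2, 0 °C → rt, evaporate; 25 (3 equiv), Et3N (slow addition), Et2O, 0 °C → rt
Reagents that add atoms: none
Why: Dehydrochlorination of acid chloride 26 by Et3N gives monoalkylketene 27, which should undergo regioselective [2+2] cycloaddition with the alkoxyalkyne (its nucleophilic CH carbon bonding to the ketene carbonyl carbon), a known cyclobutenone synthesis that puts OMe at C3 and the prenyl group at C4; the new stereocentre is formed as a racemate and is erased in the key step.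

Step 14
Reactants: 17 (4R)-5-(tert-butyldimethylsilyloxy)-4-[2,2-dimethyl-5-(triisopropylsilyloxy)-2H-chromen-8-yl]-1-(triisopropylsilyloxy)pent-1-yne; 28 3-methoxy-4-(3-methylbut-2-enyl)cyclobut-2-enone
Product: 33 2-{(2R)-3-(tert-butyldimethylsilyloxy)-2-[2,2-dimethyl-5-(triisopropylsilyloxy)-2H-chromen-8-yl]propyl}-5-methoxy-6-(3-methylbut-2-enyl)-3-(triisopropylsilyloxy)phenol, via vinylketene 29 (not isolated), via vinylcyclobutenone 30 (not isolated), via dienylketene 31 (not isolated), via cyclohexadienone 32 (not isolated)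
Conditions: PhMe (0.5 M), 28 (1.5 equiv), argon, sealed tube, 80 °C then 110 °C
Reagents that add atoms: none
Why: Heating opens cyclobutenone 28 by conrotatory four-electron electrocyclic cleavage of its C(=O)–C(sp3) bond to methoxy vinylketene 29, whose ketene C=C undergoes [2+2] cycloaddition with the electron-rich ynol ether 17 to give vinylcyclobutenone 30. A second four-electron opening gives dienylketene 31, which closes ring A by disrotatory six-electron electrocyclisation (6-membered carbocycle, bond between the ketene carbon C5 and the prenyl-bearing carbon C6) to cyclohexadienone 32 and then tautomerises to phenol 33. The closest known reaction type is the Danheiser benzannulation of cyclobutenones with trialkylsilyloxyalkynes. No stereocentre is created in 33 (the sp3 centres of 28, 30 and 32 are lost on aromatisation), and C3 is a spectator separated from the alkyne by a methylene group, so its R configuration is carried through unchanged. The step needs regioselectivity in the [2+2] event, and the polarity of the ynol ether secures it: its carbon remote from oxygen is nucleophilic and bonds to the electrophilic ketene carbonyl carbon (C4a–C5), while the oxygen-bearing carbon bonds to the ketene alpha carbon (C8–C8a), which places the chain between the free C5 hydroxyl and the silylated C8a oxygen. Chemoselectivity over the chromene and prenyl alkenes should follow from the much higher nucleophilicity of the silyloxyalkyne toward ketenes.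

Step 15
Reactants: 33 2-{(2R)-3-(tert-butyldimethylsilyloxy)-2-[2,2-dimethyl-5-(triisopropylsilyloxy)-2H-chromen-8-yl]propyl}-5-methoxy-6-(3-methylbut-2-enyl)-3-(triisopropylsilyloxy)phenol
Product: 34 tert-butyl{(2R)-3-[2,4-dimethoxy-3-(3-methylbut-2-enyl)-6-(triisopropylsilyloxy)phenyl]-2-[2,2-dimethyl-5-(triisopropylsilyloxy)-2H-chromen-8-yl]propoxy}dimethylsilane
Conditions: MeI, K2CO3, acetone, 50 °C
Reagents that add atoms: iodomethane, CI
Why: Williamson O-methylation of the only free phenol (SN2 on iodomethane) fixes C5 as a methyl ether while C8a–O stays silylated, and carbonate in dry acetone should leave the aryl and alkyl silyl ethers intact.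

Step 16
Reactants: 34 tert-butyl{(2R)-3-[2,4-dimethoxy-3-(3-methylbut-2-enyl)-6-(triisopropylsilyloxy)phenyl]-2-[2,2-dimethyl-5-(triisopropylsilyloxy)-2H-chromen-8-yl]propoxy}dimethylsilane
Product: 35 2-[(2R)-3-hydroxy-2-(5-hydroxy-2,2-dimethyl-2H-chromen-8-yl)propyl]-3,5-dimethoxy-4-(3-methylbut-2-enyl)phenol
Conditions: Bu4NF (4 equiv), THF, 0 °C → rt; aq NH4Cl
Reagents that add atoms: none
Why: Fluoride-mediated desilylation should cleave both aryl triisopropylsilyl ethers and the primary tert-butyldimethylsilyl ether in one operation, the methyl ethers, the prenyl group and the chromene being inert to Bu4NF.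

Step 17
Reactants: 35 2-[(2R)-3-hydroxy-2-(5-hydroxy-2,2-dimethyl-2H-chromen-8-yl)propyl]-3,5-dimethoxy-4-(3-methylbut-2-enyl)phenol
Product: 36 kanzonol I, 8-[(3R)-5,7-dimethoxy-6-(3-methylbut-2-enyl)-3,4-dihydro-2H-chromen-3-yl]-2,2-dimethyl-2H-chromen-5-ol
Conditions: PPh3, DIAD, THF (0.01 M), 0 °C → rt
Reagents that add atoms: none
Why: Intramolecular Mitsunobu etherification: the primary alcohol is activated as an alkoxyphosphonium ion and displaced by the C8a phenoxide in a 6-exo-tet closure of ring C (O1–C2), the ring B phenol being unable to reach C2 and dilution suppressing its intermolecular alkylation, and C3 is not a reacting centre so its R configuration is retained.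

Compound list
1 | 4-bromoresorcinol | Oc1ccc(Br)c(O)c1 | starting material
2 | 2-bromo-5-(triisopropylsilyloxy)phenol | CC(C)[Si](Oc1ccc(Br)c(O)c1)(C(C)C)C(C)C | intermediate
3 | 3-chloro-3-methylbut-1-yne | C#CC(C)(C)Cl | starting material
4 | [4-bromo-3-(2-methylbut-3-yn-2-yloxy)phenoxy]triisopropylsilane | C#CC(C)(C)Oc1cc(O[Si](C(C)C)(C(C)C)C(C)C)ccc1Br | intermediate
5 | 6-bromo-2-(3-methylbuta-1,2-dienyl)-3-(triisopropylsilyloxy)phenol (allenylphenol) | CC(C)=C=Cc1c(O)c(Br)ccc1O[Si](C(C)C)(C(C)C)C(C)C | intermediate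
6 | 8-bromo-2,2-dimethyl-5-(triisopropylsilyloxy)-2H-chromene | CC1(C)C=Cc2c(O[Si](C(C)C)(C(C)C)C(C)C)ccc(Br)c2O1 | intermediate
7 | [2,2-dimethyl-5-(triisopropylsilyloxy)-2H-chromen-8-yl]lithium (aryllithium) | [Li]c1ccc(O[Si](C(C)C)(C(C)C)C(C)C)c2c1OC(C)(C)C=C2 | intermediate
8 | lithium [2,2-dimethyl-5-(triisopropylsilyloxy)-2H-chromen-8-yl]triisopropoxyborate | CC(C)O[B-](OC(C)C)(OC(C)C)c1ccc(O[Si](C(C)C)(C(C)C)C(C)C)c2c1OC(C)(C)C=C2.[Li+] | intermediate
9 | [2,2-dimethyl-5-(triisopropylsilyloxy)-2H-chromen-8-yl]boronic acid | OB(O)c1ccc(O[Si](C(C)C)(C(C)C)C(C)C)c2c1OC(C)(C)C=C2 | intermediate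
10 | furan-2(5H)-one | O=C1OCC=C1 | starting material
11 | (4R)-4-[2,2-dimethyl-5-(triisopropylsilyloxy)-2H-chromen-8-yl]dihydrofuran-2(3H)-one | O=C1C[C@H](c2ccc(O[Si](C(C)C)(C(C)C)C(C)C)c3c2OC(C)(C)C=C3)CO1 | intermediate
12 | (4R)-4-[2,2-dimethyl-5-(triisopropylsilyloxy)-2H-chromen-8-yl]tetrahydrofuran-2-ol (lactol, both anomers) | OC1C[C@H](c2ccc(O[Si](C(C)C)(C(C)C)C(C)C)c3c2OC(C)(C)C=C3)CO1 | intermediate
13 | (2R)-2-[2,2-dimethyl-5-(triisopropylsilyloxy)-2H-chromen-8-yl]pent-4-yn-1-ol | C#CC[C@H](c1ccc(O[Si](C(C)C)(C(C)C)C(C)C)c2c1OC(C)(C)C=C2)CO | intermediate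
14 | tert-butyl{(2R)-2-[2,2-dimethyl-5-(triisopropylsilyloxy)-2H-chromen-8-yl]pent-4-ynyloxy}dimethylsilane | C#CC[C@H](c1ccc(O[Si](C(C)C)(C(C)C)C(C)C)c2c1OC(C)(C)C=C2)CO[Si](C)(C)C(C)(C)C | intermediate
15 | lithium acetylide of 14 | [Li]C#CC[C@H](c1ccc(O[Si](C(C)C)(C(C)C)C(C)C)c2c1OC(C)(C)C=C2)CO[Si](C)(C)C(C)(C)C | intermediate
16 | lithium (4R)-5-(tert-butyldimethylsilyloxy)-4-[2,2-dimethyl-5-(triisopropylsilyloxy)-2H-chromen-8-yl]pent-1-yn-1-olate (lithium ynolate) | [Li]OC#CC[C@H](c1ccc(O[Si](C(C)C)(C(C)C)C(C)C)c2c1OC(C)(C)C=C2)CO[Si](C)(C)C(C)(C)C | intermediate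
17 | (4R)-5-(tert-butyldimethylsilyloxy)-4-[2,2-dimethyl-5-(triisopropylsilyloxy)-2H-chromen-8-yl]-1-(triisopropylsilyloxy)pent-1-yne | CC(C)[Si](OC#CC[C@H](c1ccc(O[Si](C(C)C)(C(C)C)C(C)C)c2c1OC(C)(C)C=C2)CO[Si](C)(C)C(C)(C)C)(C(C)C)C(C)C | intermediate
18 | 2-methylbut-3-en-2-ol | C=CC(C)(C)O | starting material
19 | triethyl orthoacetate | CCOC(C)(OCC)OCC | starting material
20 | 3-(1-ethoxyvinyloxy)-3-methylbut-1-ene (ketene acetal) | C=C(OCC)OC(C)(C)C=C | intermediate
21 | ethyl 5-methylhex-4-enoate | CCOC(=O)CCC=C(C)C | intermediate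
22 | 5-methylhex-4-enoic acid | OC(=O)CCC=C(C)C | intermediate
23 | chloroacetaldehyde dimethyl acetal | COC(CCl)OC | starting material
24 | sodium methoxyacetylide | COC#C[Na] | intermediate
25 | methoxyacetylene | COC#C | intermediate
26 | 5-methylhex-4-enoyl chloride | ClC(=O)CCC=C(C)C | intermediate
27 | 5-methylhexa-1,4-dien-1-one (prenylketene) | O=C=CCC=C(C)C | intermediate
28 | 3-methoxy-4-(3-methylbut-2-enyl)cyclobut-2-enone (racemic) | COC1=CC(=O)C1CC=C(C)C | intermediate
29 | 3-methoxy-7-methylocta-1,3,6-trien-1-one (vinylketene) | O=C=CC(OC)=CCC=C(C)C | intermediate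
30 | 2-{(2R)-3-(tert-butyldimethylsilyloxy)-2-[2,2-dimethyl-5-(triisopropylsilyloxy)-2H-chromen-8-yl]propyl}-4-(1-methoxy-5-methylhexa-1,4-dienyl)-3-(triisopropylsilyloxy)cyclobut-2-enone (vinylcyclobutenone, both epimers at C4 of the four-membered ring) | O=C1C(C[C@H](c2ccc(O[Si](C(C)C)(C(C)C)C(C)C)c3c2OC(C)(C)C=C3)CO[Si](C)(C)C(C)(C)C)=C(O[Si](C(C)C)(C(C)C)C(C)C)C1C(OC)=CCC=C(C)C | intermediate
31 | 2-{(2R)-3-(tert-butyldimethylsilyloxy)-2-[2,2-dimethyl-5-(triisopropylsilyloxy)-2H-chromen-8-yl]propyl}-5-methoxy-9-methyl-3-(triisopropylsilyloxy)deca-1,3,5,8-tetraen-1-one (dienylketene) | O=C=C(C[C@H](c1ccc(O[Si](C(C)C)(C(C)C)C(C)C)c2c1OC(C)(C)C=C2)CO[Si](C)(C)C(C)(C)C)C(O[Si](C(C)C)(C(C)C)C(C)C)=CC(OC)=CCC=C(C)C | intermediate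
32 | 2-{(2R)-3-(tert-butyldimethylsilyloxy)-2-[2,2-dimethyl-5-(triisopropylsilyloxy)-2H-chromen-8-yl]propyl}-5-methoxy-6-(3-methylbut-2-enyl)-3-(triisopropylsilyloxy)cyclohexa-2,4-dienone (both epimers at C6 of the ring) | O=C1C(C[C@H](c2ccc(O[Si](C(C)C)(C(C)C)C(C)C)c3c2OC(C)(C)C=C3)CO[Si](C)(C)C(C)(C)C)=C(O[Si](C(C)C)(C(C)C)C(C)C)C=C(OC)C1CC=C(C)C | intermediate
33 | 2-{(2R)-3-(tert-butyldimethylsilyloxy)-2-[2,2-dimethyl-5-(triisopropylsilyloxy)-2H-chromen-8-yl]propyl}-5-methoxy-6-(3-methylbut-2-enyl)-3-(triisopropylsilyloxy)phenol | COc1cc(O[Si](C(C)C)(C(C)C)C(C)C)c(C[C@H](c2ccc(O[Si](C(C)C)(C(C)C)C(C)C)c3c2OC(C)(C)C=C3)CO[Si](C)(C)C(C)(C)C)c(O)c1CC=C(C)C | intermediate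
34 | tert-butyl{(2R)-3-[2,4-dimethoxy-3-(3-methylbut-2-enyl)-6-(triisopropylsilyloxy)phenyl]-2-[2,2-dimethyl-5-(triisopropylsilyloxy)-2H-chromen-8-yl]propoxy}dimethylsilane | COc1cc(O[Si](C(C)C)(C(C)C)C(C)C)c(C[C@H](c2ccc(O[Si](C(C)C)(C(C)C)C(C)C)c3c2OC(C)(C)C=C3)CO[Si](C)(C)C(C)(C)C)c(OC)c1CC=C(C)C | intermediate
35 | 2-[(2R)-3-hydroxy-2-(5-hydroxy-2,2-dimethyl-2H-chromen-8-yl)propyl]-3,5-dimethoxy-4-(3-methylbut-2-enyl)phenol | COc1cc(O)c(C[C@H](c2ccc(O)c3c2OC(C)(C)C=C3)CO)c(OC)c1CC=C(C)C | intermediate
36 | kanzonol I, 8-[(3R)-5,7-dimethoxy-6-(3-methylbut-2-enyl)-3,4-dihydro-2H-chromen-3-yl]-2,2-dimethyl-2H-chromen-5-ol | COc1cc2c(c(OC)c1CC=C(C)C)C[C@H](c1ccc(O)c3c1OC(C)(C)C=C3)CO2 | target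

Total step count: 17. Longest linear sequence: 13 steps (steps 1–9 and 14–17).

Steps most likely to fail

Step 14 (key step). The vinylogous-ester cyclobutenone may open too slowly, so that the ynol ether is consumed by thermal decomposition, or the vinylketene may be intercepted by the product phenol, before the cascade is complete. The fallback sets out from 17 and generates the same vinylketene without heating.
- Methyl acetoacetate is alkylated at C4 through its dianion (NaH then n-BuLi, THF, 0 °C) with 1-bromo-3-methylbut-2-ene to give methyl 7-methyl-3-oxooct-6-enoate F1.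
- Trimethyl orthoformate and catalytic H2SO4 in methanol convert it into methyl (2E)-3-methoxy-7-methylocta-2,6-dienoate F2.
- LiOH in THF/water gives (2E)-3-methoxy-7-methylocta-2,6-dienoic acid F3, and oxalyl chloride gives (2E)-3-methoxy-7-methylocta-2,6-dienoyl chloride F4.
- Slow addition of Et3N to F4 and 17 in CH2Cl2 at room temperature removes a gamma hydrogen (1,4-dehydrochlorination) and forms vinylketene 29, which 17 traps as vinylcyclobutenone 30.
- After filtration of the ammonium salt, 30 is heated alone in toluene (80–110 °C) and passes through 31 and 32 to 33, where the fallback rejoins the route.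

Step 5. Protodeboronation of the electron-rich, ortho-oxygenated boronic acid may outrun insertion into the weakly reactive five-membered lactone, and ligand-free rhodium may erode the enantioselectivity. The fallback sets out from 9 and separates C–C bond formation from stereocontrol.
- Suzuki coupling of 9 with 4-bromofuran-2(5H)-one (Pd(PPh3)4, KF, THF/H2O, 60 °C) gives 4-[2,2-dimethyl-5-(triisopropylsilyloxy)-2H-chromen-8-yl]furan-2(5H)-one F5.
- Copper hydride asymmetric conjugate reduction of F5 (Cu(OAc)2, p-tol-BINAP, polymethylhydrosiloxane, t-BuOH, toluene, 0 °C) sets the stereocentre; the ligand antipode is chosen to give R.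
- The electron-poor butenolide alkene should be reduced in preference to the chromene alkene, and the fallback rejoins the route at 11.

Step 9. Oxygen transfer to the acetylide may be incomplete, or the ynolate may be protonated or silylated on carbon at the quench, so that the ynol ether is not obtained cleanly. The fallback sets out from 9 and reaches the ynolate from an ester instead of an alkyne.
- Wittig olefination of (tert-butyldimethylsilyloxy)acetaldehyde with ethyl (triphenylphosphoranylidene)acetate gives ethyl (2E)-4-(tert-butyldimethylsilyloxy)but-2-enoate F6.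
- Rhodium/BINAP-catalysed 1,4-addition of 9 to F6 (catalyst system of step 5, but with (S)-BINAP) gives ethyl (3R)-4-(tert-butyldimethylsilyloxy)-3-[2,2-dimethyl-5-(triisopropylsilyloxy)-2H-chromen-8-yl]butanoate F7.
- The BINAP antipode is confirmed by desilylative lactonisation of a sample of F7 to 11.
- Kowalski homologation of F7 (LiCHBr2 from CH2Br2 and lithium 2,2,6,6-tetramethylpiperidide, THF, −78 °C; LiN(SiMe3)2; n-BuLi, −78 °C → rt) gives ynolate 16.
- O-Silylation of 16 with TIPSCl gives 17, where the fallback rejoins the route.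

Further compounds
F1 | step 14 | methyl 7-methyl-3-oxooct-6-enoate | COC(=O)CC(=O)CCC=C(C)C
F2 | step 14 | methyl (2E)-3-methoxy-7-methylocta-2,6-dienoate | CO/C(CCC=C(C)C)=C/C(=O)OC
F3 | step 14 | (2E)-3-methoxy-7-methylocta-2,6-dienoic acid | CO/C(CCC=C(C)C)=C/C(=O)O
F4 | step 14 | (2E)-3-methoxy-7-methylocta-2,6-dienoyl chloride | CO/C(CCC=C(C)C)=C/C(=O)Cl
F5 | step 5 | 4-[2,2-dimethyl-5-(triisopropylsilyloxy)-2H-chromen-8-yl]furan-2(5H)-one | O=C1C=C(c2ccc(O[Si](C(C)C)(C(C)C)C(C)C)c3c2OC(C)(C)C=C3)CO1
F6 | step 9 | ethyl (2E)-4-(tert-butyldimethylsilyloxy)but-2-enoate | CCOC(=O)/C=C/CO[Si](C)(C)C(C)(C)C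
F7 | step 9 | ethyl (3R)-4-(tert-butyldimethylsilyloxy)-3-[2,2-dimethyl-5-(triisopropylsilyloxy)-2H-chromen-8-yl]butanoate | CCOC(=O)C[C@H](c1ccc(O[Si](C(C)C)(C(C)C)C(C)C)c2c1OC(C)(C)C=C2)CO[Si](C)(C)C(C)(C)C
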